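**Plan**

- Retrosynthesis: O-demethylation comes last. The bond from the ring A C2 oxygen to C1 of ring B is traced back, by re-inserting CO, to a 19-membered aryl benzoate lactone, which is opened at its ester C–O bond to a seco hydroxy acid.
- The two ethano bridges (B–C and D–A) are cut as stilbene C=C bonds (two Wittig reactions), and the C–O–D ether is cut at the ring C C2–O bond (SNAr on a 2-fluorobenzaldehyde).
- Enabling feature (ring A: C1 OH, C2 O, C4 CH2; ring B: C1 O, C4 CH2; ring C: C1 CH2, C2 O, C3 OH; ring D: C1 O, C3 CH2): the oxygen on C2 of ring A is bonded to C1 of ring B, a para-phenylene carbon with two unsubstituted ortho positions. A C=O placed between that oxygen and C1 therefore gives an unhindered benzoate of the ring A phenol.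
- Forward: ring D phosphonium salt plus ring A aldehyde, then ring C by SNAr, then ring B by Wittig give the open chain. After hydrogenation and saponification the 19-membered lactone is the first ring; it is contracted to the 18-membered macrocycle, and demethylation ends the route.
- Stereochemistry: the target has no stereocentre; both olefins are carried as E/Z mixtures and erased by hydrogenation.

Key step: step 8

Remark: O-benzylisovanillin (3) and the ring B phosphonium salt (8) are taken as purchased; each is one routine step from isovanillin or methyl 4-(bromomethyl)benzoate if it has to be made.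

**Route**

Step 1
Reactants: 1 3-hydroxybenzyl alcohol
Product: 2 (3-hydroxybenzyl)triphenylphosphonium bromide
Conditions: PPh3·HBr (1.05 equiv), MeCN, reflux
Reagents that add atoms: triphenylphosphine hydrobromide, [Br-].[PH+](c1ccccc1)(c1ccccc1)c1ccccc1
Why: Direct phosphonium salt formation, in which the benzylic alcohol is activated by the acid and substituted by triphenylphosphine, a standard one-step route to hydroxybenzylphosphonium salts that leaves the phenol untouched.

Step 2
Reactants: 2 (3-hydroxybenzyl)triphenylphosphonium bromide; 3 3-(benzyloxy)-4-methoxybenzaldehyde (O-benzylisovanillin)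
Product: 5 3-{2-[3-(benzyloxy)-4-methoxyphenyl]ethenyl}phenol (E/Z mixture), via phenoxide ylide 4 (not isolated)
Conditions: KOtBu (2.2 equiv), THF, 0 °C to rt; then aq. HCl
Reagents that add atoms: none
Why: Wittig olefination, in which the first equivalent of base forms the phenoxide and the second the semi-stabilised benzylic ylide that condenses with the aldehyde; the double-bond geometry is of no consequence because the olefin is hydrogenated in step 5.

Step 3
Reactants: 5 3-{2-[3-(benzyloxy)-4-methoxyphenyl]ethenyl}phenol; 6 2-fluoro-3-methoxybenzaldehyde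
Product: 7 2-(3-{2-[3-(benzyloxy)-4-methoxyphenyl]ethenyl}phenoxy)-3-methoxybenzaldehyde (E/Z mixture)
Conditions: K2CO3 (2 equiv), DMF, 120 °C, N2
Reagents that add atoms: none
Why: Nucleophilic aromatic substitution (SNAr, addition–elimination), in which the ortho-formyl group activates the C–F carbon and stabilises the Meisenheimer adduct, so the potassium phenoxide of 5 should displace fluoride without touching the benzyl ether or the olefin.

Step 4
Reactants: 7 2-(3-{2-[3-(benzyloxy)-4-methoxyphenyl]ethenyl}phenoxy)-3-methoxybenzaldehyde; 8 [4-(methoxycarbonyl)benzyl]triphenylphosphonium bromide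
Product: 10 methyl 4-{2-[2-(3-{2-[3-(benzyloxy)-4-methoxyphenyl]ethenyl}phenoxy)-3-methoxyphenyl]ethenyl}benzoate (E/Z mixture at both double bonds), via ester ylide 9 (not isolated)
Conditions: K2CO3 (3 equiv), 18-crown-6 (10 mol %), CH2Cl2, reflux
Reagents that add atoms: none
Why: Wittig olefination under solid–liquid phase-transfer conditions, in which the ester-substituted benzylic ylide forms with carbonate alone and adds to the aryl aldehyde while the methyl ester and the aryl ethers are inert to this weak base.

Step 5
Reactants: 10 methyl 4-{2-[2-(3-{2-[3-(benzyloxy)-4-methoxyphenyl]ethenyl}phenoxy)-3-methoxyphenyl]ethenyl}benzoate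
Product: 12 methyl 4-{2-[2-(3-{2-[3-hydroxy-4-methoxyphenyl]ethyl}phenoxy)-3-methoxyphenyl]ethyl}benzoate, via saturated benzyl ether 11 (not isolated)
Conditions: H2 (1 atm), 10% Pd/C, EtOAc/MeOH, rt
Reagents that add atoms: none
Why: Heterogeneous catalytic hydrogenation, in which palladium on carbon saturates both stilbene double bonds and then hydrogenolyses the benzyl ether, while the diaryl ether, the methyl ethers and the benzoate ester are stable under these mild conditions.

Step 6
Reactants: 12 methyl 4-{2-[2-(3-{2-[3-hydroxy-4-methoxyphenyl]ethyl}phenoxy)-3-methoxyphenyl]ethyl}benzoate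
Product: 13 4-{2-[2-(3-{2-[3-hydroxy-4-methoxyphenyl]ethyl}phenoxy)-3-methoxyphenyl]ethyl}benzoic acid
Conditions: LiOH·H2O (5 equiv), THF/MeOH/H2O, 50 °C; then 1 M HCl
Reagents that add atoms: lithium hydroxide, [Li+].[OH-]
Why: Saponification (acyl–oxygen ester hydrolysis), in which hydroxide adds to the unhindered methyl benzoate and expels methoxide, and acidification returns the free phenol and carboxylic acid with all ether bonds intact.

Step 7
Reactants: 13 4-{2-[2-(3-{2-[3-hydroxy-4-methoxyphenyl]ethyl}phenoxy)-3-methoxyphenyl]ethyl}benzoic acid
Product: 15 19-membered macrolactone (ring B C1–C(=O)–O–C2 of ring A; OMe on ring A C1 and ring C C3), via mixed anhydride 14 (not isolated)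
Conditions: MNBA (2-methyl-6-nitrobenzoic anhydride, 1.5 equiv), DMAP (6 equiv), CH2Cl2 (final 1 mM), 13 added by syringe pump over 12 h, rt to 40 °C
Reagents that add atoms: none
Why: Shiina macrolactonization, in which the carboxylate forms a mixed anhydride with the hindered nitrobenzoic anhydride, DMAP transfers the unhindered aroyl group selectively, and slow addition at high dilution should let the flexible chain close the unstrained 19-membered aryl ester in preference to oligomerisation.

Step 8
Reactants: 15 19-membered macrolactone
Product: 16 marchantin C dimethyl ether (18-membered macrocycle; OMe on ring A C1 and ring C C3)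
Conditions: Ni(cod)2 [bis(1,5-cyclooctadiene)nickel] (20 mol %), dcypt [3,4-bis(dicyclohexylphosphino)thiophene] (40 mol %), K3PO4 (1.5 equiv), mesitylene (0.02 M), 160 °C, slow argon sweep
Reagents that add atoms: none
Why: Proposed new method: the electron-rich zerovalent nickel–dcypt complex should add oxidatively into the acyl C–O bond of the lactone (a 20-membered acylnickel aryloxide), lose CO by de-insertion and sweep-out to give a 19-membered arylnickel aryloxide, and form the bond between the ring A oxygen and C1 of ring B by C–O reductive elimination. The closest known reaction type is the intermolecular nickel- or palladium-catalysed decarbonylative etherification of aryl esters with this ligand, established mainly for azinecarboxylates; oxidative addition and CO extrusion of plain aryl benzoates are known from decarbonylative cross-couplings, so the unprecedented elementary step is C–O reductive elimination from a non-heteroaryl divalent nickel centre inside a macrocycle. The 18-membered ring arises by one-atom contraction of the 19-membered ring, an intramolecular reductive elimination in which the bisphosphine holds aryl and aryloxide cis and the tether prevents them from separating, which rules out crossover. No stereocentre is formed. The step needs cleavage of the acyl C–O bond in preference to the aryl–OMe and diaryl ether C–O bonds; the weaker, more electrophilic ester linkage, the absence of ortho substituents on ring B and the lack of any reductant or transmetalating partner should secure this, while the electron-rich 2-methoxyaryloxide should favour the final C–O bond formation.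

Step 9
Reactants: 16 marchantin C dimethyl ether
Product: 17 marchantin C
Conditions: BBr3 (6 equiv), CH2Cl2, −78 °C to rt; then H2O
Reagents that add atoms: none
Why: Lewis acid-mediated aryl methyl ether cleavage, in which BBr3 coordinates each methoxy oxygen and bromide removes the methyl group by SN2 attack, whereas the diaryl ether oxygens cannot be dealkylated in this way, so hydrolysis of the aryl borates should release the target.

**Compound list**

1 | 3-hydroxybenzyl alcohol | OCc1cccc(O)c1 | starting material
2 | (3-hydroxybenzyl)triphenylphosphonium bromide | [Br-].Oc1cccc(C[P+](c2ccccc2)(c2ccccc2)c2ccccc2)c1 | intermediate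
3 | 3-(benzyloxy)-4-methoxybenzaldehyde (O-benzylisovanillin) | COc1ccc(C=O)cc1OCc1ccccc1 | starting material
4 | potassium 3-[(triphenylphosphoranylidene)methyl]phenolate (phenoxide ylide, not isolated) | [K+].[O-]c1cccc(C=P(c2ccccc2)(c2ccccc2)c2ccccc2)c1 | intermediate
5 | 3-{2-[3-(benzyloxy)-4-methoxyphenyl]ethenyl}phenol (E/Z mixture) | COc1ccc(C=Cc2cccc(O)c2)cc1OCc1ccccc1 | intermediate
6 | 2-fluoro-3-methoxybenzaldehyde | COc1cccc(C=O)c1F | starting material
7 | 2-(3-{2-[3-(benzyloxy)-4-methoxyphenyl]ethenyl}phenoxy)-3-methoxybenzaldehyde (E/Z mixture) | COc1ccc(C=Cc2cccc(Oc3c(OC)cccc3C=O)c2)cc1OCc1ccccc1 | intermediate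
8 | [4-(methoxycarbonyl)benzyl]triphenylphosphonium bromide | [Br-].COC(=O)c1ccc(C[P+](c2ccccc2)(c2ccccc2)c2ccccc2)cc1 | starting material
9 | methyl 4-[(triphenylphosphoranylidene)methyl]benzoate (ester ylide, not isolated) | COC(=O)c1ccc(C=P(c2ccccc2)(c2ccccc2)c2ccccc2)cc1 | intermediate
10 | methyl 4-{2-[2-(3-{2-[3-(benzyloxy)-4-methoxyphenyl]ethenyl}phenoxy)-3-methoxyphenyl]ethenyl}benzoate (E/Z mixture at both double bonds) | COC(=O)c1ccc(C=Cc2cccc(OC)c2Oc2cccc(C=Cc3ccc(OC)c(OCc4ccccc4)c3)c2)cc1 | intermediate
11 | methyl 4-{2-[2-(3-{2-[3-(benzyloxy)-4-methoxyphenyl]ethyl}phenoxy)-3-methoxyphenyl]ethyl}benzoate (saturated benzyl ether, not isolated) | COC(=O)c1ccc(CCc2cccc(OC)c2Oc2cccc(CCc3ccc(OC)c(OCc4ccccc4)c3)c2)cc1 | intermediate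
12 | methyl 4-{2-[2-(3-{2-[3-hydroxy-4-methoxyphenyl]ethyl}phenoxy)-3-methoxyphenyl]ethyl}benzoate | COC(=O)c1ccc(CCc2cccc(OC)c2Oc2cccc(CCc3ccc(OC)c(O)c3)c2)cc1 | intermediate
13 | 4-{2-[2-(3-{2-[3-hydroxy-4-methoxyphenyl]ethyl}phenoxy)-3-methoxyphenyl]ethyl}benzoic acid | OC(=O)c1ccc(CCc2cccc(OC)c2Oc2cccc(CCc3ccc(OC)c(O)c3)c2)cc1 | intermediate
14 | mixed anhydride of 13 with 2-methyl-6-nitrobenzoic acid (not isolated) | O=C(OC(=O)c1c(C)cccc1[N+](=O)[O-])c1ccc(CCc2cccc(OC)c2Oc2cccc(CCc3ccc(OC)c(O)c3)c2)cc1 | intermediate
15 | 19-membered macrolactone (ring B benzoate of the ring A C2 oxygen; OMe on ring A C1 and ring C C3) | O=C1Oc2cc(ccc2OC)CCc2cccc(c2)Oc2c(OC)cccc2CCc2ccc1cc2 | intermediate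
16 | marchantin C dimethyl ether (18-membered macrocycle) | COc1ccc2cc1Oc1ccc(cc1)CCc1cccc(OC)c1Oc1cccc(c1)CC2 | intermediate
17 | marchantin C | Oc1ccc2cc1Oc1ccc(cc1)CCc1cccc(O)c1Oc1cccc(c1)CC2 | target

**Step count**

Total: 9 steps. Longest linear sequence: 9 steps (1 to 17); compounds 3, 6 and 8 are purchased.

**Steps most likely to fail**

1. Step 8 (new method). The arylnickel aryloxide formed after oxidative addition and CO loss may not undergo C–O reductive elimination, because the aryl group is not an azine. The catalyst would then rest as a nickel carbonyl, or the intermediate would be diverted to protodemetalated, ring-opened material, and no turnover would occur. The fallback uses known chemistry only; it sets out from 7 and comes back at 16. Wittig olefination of 7 with commercial (4-bromobenzyl)triphenylphosphonium bromide (K2CO3, 18-crown-6, CH2Cl2, reflux) should give the bromo bis-stilbene F1. Diimide reduction (TsNHNH2, NaOAc, THF/H2O, reflux) should saturate both double bonds without touching the C–Br bond and give the bibenzyl bromide F2. BCl3 with pentamethylbenzene (CH2Cl2, −78 °C) should remove the benzyl group selectively and give the bromo phenol F3. An intramolecular Ullmann diaryl ether coupling (CuI, N,N-dimethylglycine, Cs2CO3, dioxane, 100 °C, high dilution) should then close the 18-membered ring directly to 16.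

2. Step 7. Intermolecular acylation (dimer and oligomer formation) may outrun closure of the 19-membered ring by the weakly nucleophilic ortho-methoxy phenol. The fallback changes the oxidation level at which the ring is closed; it sets out from 12 and comes back at 15. Reduction of the methyl ester of 12 with iBu2AlH (DIBAL-H, CH2Cl2, −78 to 0 °C) should give the benzylic alcohol F4, and MnO2 (CH2Cl2, rt) should oxidise it to the hydroxy aldehyde F5. An N-heterocyclic carbene-catalysed oxidative macrolactonization (triazolium precatalyst, DBU, 3,3',5,5'-tetra-tert-butyldiphenoquinone, THF, high dilution) should then acylate the phenol through an acyl azolium that is present only in catalytic concentration, which disfavours chain–chain coupling, and give 15.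

3. Step 3. Addition–elimination at a C–F carbon flanked by two ortho substituents may be sluggish, with base-induced degradation of the aldehyde at the temperature required. The fallback sets out from 5 and comes back at 7 without any new compound. Copper-catalysed Ullmann-type coupling of phenol 5 with commercial 2-bromo-3-methoxybenzaldehyde (CuI, picolinic acid, K3PO4, DMSO, 90 °C) forms the C–O bond at copper instead of through a Meisenheimer adduct.

Further compounds
F1 | step 8 | 2-(3-{2-[3-(benzyloxy)-4-methoxyphenyl]ethenyl}phenoxy)-1-[2-(4-bromophenyl)ethenyl]-3-methoxybenzene (bromo bis-stilbene, E/Z mixture) | Brc1ccc(C=Cc2cccc(OC)c2Oc2cccc(C=Cc3ccc(OC)c(OCc4ccccc4)c3)c2)cc1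
F2 | step 8 | 2-(3-{2-[3-(benzyloxy)-4-methoxyphenyl]ethyl}phenoxy)-1-[2-(4-bromophenyl)ethyl]-3-methoxybenzene (bibenzyl bromide) | Brc1ccc(CCc2cccc(OC)c2Oc2cccc(CCc3ccc(OC)c(OCc4ccccc4)c3)c2)cc1
F3 | step 8 | 5-[2-(3-{2-[2-(4-bromophenyl)ethyl]-6-methoxyphenoxy}phenyl)ethyl]-2-methoxyphenol (bromo phenol) | Brc1ccc(CCc2cccc(OC)c2Oc2cccc(CCc3ccc(OC)c(O)c3)c2)cc1
F4 | step 7 | 5-{2-[3-(2-{2-[4-(hydroxymethyl)phenyl]ethyl}-6-methoxyphenoxy)phenyl]ethyl}-2-methoxyphenol (benzylic alcohol) | OCc1ccc(CCc2cccc(OC)c2Oc2cccc(CCc3ccc(OC)c(O)c3)c2)cc1
F5 | step 7 | 4-{2-[2-(3-{2-[3-hydroxy-4-methoxyphenyl]ethyl}phenoxy)-3-methoxyphenyl]ethyl}benzaldehyde (hydroxy aldehyde) | O=Cc1ccc(CCc2cccc(OC)c2Oc2cccc(CCc3ccc(OC)c(O)c3)c2)cc1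
F0 | step 3 | none | none
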